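## The problem

The target 31 is a daucane-type sesquiterpenoid ester: a cyclopentane (C1–C5) trans-fused through C1 and C5 to a cycloheptenone (C1, C5–C10). Numbering used throughout: C1 is the methyl-bearing fusion carbon, C2 and C3 the cyclopentane CH2 groups, C4 the carbon carrying isopropyl and the 4-hydroxybenzoate, C5 the fusion CH, C6 the CHOH, C7=C8(CH3) the alkene, C9 the ketone and C10 the CH2 between C9 and C1. β is the face of H-5, α the face of the C1 methyl.

There are four stereocentres (1R,4R,5S,6S): quaternary C1, fully substituted C4 with its oxygen on the α-face, C5, and C6 with its hydroxyl on the β-face. C1 has no neighbour to lean on and must be set by a chiral catalyst. From there a relay is possible: C1 directs C5, C5 directs C4, and the finished ring fusion directs C6.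

Three things are fragile. The tertiary aryl ester sits 1,3 to the free secondary C6 hydroxyl and can migrate to that less hindered oxygen under base. The γ-hydroxy enone does not tolerate base. Every intermediate with a carbonyl at C6 and an oxygen on C4 is an aldol that can cleave or eliminate. In addition, the C4 hydroxyl is hindered enough that its esterification has to be timed deliberately.

The structural feature that opens the route is that C6 is bonded to C7, and C7=C8(CH3)–C9(=O) is an isopropenyl carbinol in disguise. An aldehyde carbon C6 on C5 and an isopropenyl group on C9, at the end of the C10 arm, are the two partners of a carbonyl-ene reaction. That reaction forms C6–C7, the C6 hydroxyl and the seven-membered ring together.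

## Retrosynthesis

**Enone and free hydroxyls (31 ⇒ 30 ⇒ 29).** No skeletal bond is cut. The two silyl ethers of 30 are removed last under acidic fluoride, so no alkoxide ever faces the tertiary ester. The endocyclic enone 30 is the conjugated, more substituted isomer of the α-methylene ketone 29, so the forward step only has to move a double bond downhill.

**C9 oxidation state and the C4–O acyl bond (29 ⇒ 28 ⇒ 27 ⇒ 22 + 25).** The ketone comes from the 4-methoxybenzyl-protected allylic alcohol 27. The ester is cut at the O–acyl bond to the tertiary alcohol 22 and acid chloride 25 (from 23 through 24). This cut is placed before any ketone exists because a hindered tertiary alcohol is acylated reliably only as its alkoxide. It is placed after the ring closure because an ester on C4 would migrate to a free C6 oxygen and would make the C6 aldehyde prone to β-elimination.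

**Hydroxyl differentiation (22 ⇒ 21 ⇒ 20).** No skeletal bond is cut. The 4,6-diol 21 is distinguished by hindrance (secondary against tertiary), which is more dependable than selective cleavage of one silyl ether beside another.

**Ring closure at C6–C7 (20 ⇒ 19).** The key cut opens the seven-membered ring to aldehyde 19. The neighbouring cuts were weighed against it. C7–C8 would need an aldol condensation on a substrate whose C6 centre is α to the reacting aldehyde. C1–C10 would need a quaternary centre made during ring closure. The C6–C7 cut leaves a monocyclic cyclopentane with all fifteen skeletal carbons and only three stereocentres. It asks the forward reaction for one thing beyond bond formation: the right face of the aldehyde.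

**Side arm (19 ⇒ 17 ⇒ 16 ⇒ 14 + 15).** The C8–C9 bond is cut to aldehyde 14 and the isopropenyl Grignard reagent 15. The C9 configuration is irrelevant because C9 ends as a ketone. The C6 aldehyde of 19 is unmasked from a primary triethylsilyl ether by direct oxidation, which saves a deprotection.

**C4–isopropyl bond (14 ⇒ 13 ⇒ 12 ⇒ 10 + 11).** The tertiary carbinol is cut to ketone 10 and the isopropyl Grignard reagent 11. The forward addition must come anti to the C5 substituent. That is the normal course for a 2-substituted cyclopentanone and gives the C4 oxygen cis to C6 and to the C1 methyl.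

**C1–CH3 and C5–C6 (10 ⇒ 9 ⇒ 5 + 6 + 7).** Both bonds are cut in one operation to enone 5, trimethylaluminium 6 and formaldehyde 7. The conjugate addition sets C1 under ligand control and the regiodefined enolate is captured at C5. The forward step must place C6 trans to the bulkier acetate arm.

**C1–C10 (5 ⇒ 1 + 2).** The enone is cut to the vinylogous ester 1 and tert-butyl acetate 2, joined by 1,2-addition and carbonyl transposition.

## Roads not taken

**Alternative 1:** The hydroazulene is traced to a cis-decalin in which C1 is bonded to C6. A semipinacol shift of the all-cis mesylate A2 moves C1 from C6 to C5 with loss of mesylate and gives hydroazulenone A1.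

- Merits: the carbon skeleton comes from Robinson annulation chemistry. The 1,2-shift is stereospecific (inversion at C5, retention at C1), so the ring fusion is fixed without relying on steric discrimination. The free C4 hydroxyl of A1 can direct reduction of the C6 ketone to the β-alcohol.
- Weak points: A2 needs three contiguous oxygenated centres in an all-cis array, a mesylate placed selectively on the secondary oxygen between two tertiary ones, and a conformation with the C5–O bond antiperiplanar to C1–C6. In A1 the fusion carbon C5 is α to the C6 ketone and can epimerise, and A1 is an aldol of the C4 carbinol. After the shift the C7=C8 double bond, the C9 ketone and the ester still have to be introduced.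
- Comparison: this road is better in the certainty of the C1/C5 relationship. The chosen plan sets against that a much shorter path to its ring-closure substrate, and a cyclisation product 20 that already carries C6 as the alcohol and every carbon of the enone.

**Alternative 2:** The cuts are C1–CH3 and C5–C6, as in the chosen plan, but the enolate of enone A4 (after CuTC/phosphoramidite-catalysed addition of 6) is captured by aldehyde A5 to give aldol A3. The ring would be closed later at C7–C8 by aldol condensation, after ozonolysis to the C9 ketone and acetal hydrolysis.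

- Merits: C1, C5 and C6 are set in one step. The condensation delivers the C7=C8 enone directly, with no double-bond isomerisation and no adjustment of oxidation state at C9. In these respects it is better than the chosen plan.
- Weak points: the C6 configuration rests on the simple and facial selectivity of a hindered aluminium enolate with an α-alkoxy aldehyde. At the ring-closing stage C6 is α to the reacting aldehyde and can epimerise or eliminate. The ethyl ketone must enolise toward C8 and not C10, and seven-membered aldol closure is reversible.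
- Comparison: step counts are similar. The chosen plan gives up about three steps (isomerisation and protecting-group changes). In return it has an irreversible Lewis-acid ring closure in which C6 is never enolisable, and a tested way to correct C6 by directed reduction.

**Alternative 3:** The cuts are C1–C10 and C7–C8. Rh2(S-PTAD)4 converts diazo ester A8 into a vinylcarbenoid that cyclopropanates the vinyl group of diene A7. Cope rearrangement of the cis-divinylcyclopropane gives cycloheptadiene A6.

- Merits: it is the most convergent. The seven-membered ring and quaternary C1 form in one catalytic enantioselective step from two small pieces. C9 arrives oxygenated. The C5=C6 alkene could in principle deliver H-5 and the 6β-hydroxyl by one hydroboration anti to the angular methyl.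
- Weak points: the Cope rearrangement must build a quaternary centre from a fully substituted alkene terminus next to a ketal. C8 carries an ester where the target has a methyl. The C4 carbinol, the C7=C8 unsaturation and the hydroboration in the presence of a second alkene all remain to be done after the key step.
- Comparison: on paper this reaches the bicyclic core in fewer steps and fixes C1 in the ring-forming step. The chosen plan sets against it that every step up to the cyclisation is a standard transformation and that the C4/C6/C9 oxygen pattern is carried through without redox detours at C8.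

Key step: step 10

Assumption: the sense of induction of the phosphoramidite in step 2 is assigned by analogy with related 3-substituted cycloalkenones; the ligand antipode that gives (1R) is the one used.
Remark: compounds 16–28 are carried as mixtures of C9 epimers, which converge on ketone 29.

## Route

Step 1
Reactants: 1 3-ethoxycyclopent-2-en-1-one; 2 tert-butyl acetate
Product: 5 tert-butyl 2-(3-oxocyclopent-1-en-1-yl)acetate, via lithium ester enolate 3 (not isolated), via lithium alkoxide adduct 4 (not isolated)
Conditions: LiN(iPr)2, THF, −78 °C; then 1, −78 to 0 °C; then 2 M HCl, rt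
Reagents that add atoms: water O
Why: Stork–Danheiser sequence: the ester enolate adds 1,2 to the vinylogous ester, and acid hydrolysis of the enol ether with loss of water transposes the carbonyl to give the 3-substituted enone. The tert-butyl ester resists self-condensation and the brief acid treatment.

Step 2
Reactants: 5 tert-butyl 2-(3-oxocyclopent-1-en-1-yl)acetate; 6 trimethylaluminium; 7 formaldehyde
Product: 9 tert-butyl 2-[(1R,2S)-2-(hydroxymethyl)-1-methyl-3-oxocyclopentyl]acetate, via dimethylaluminium enolate 8 (not isolated)
Conditions: copper thiophene-2-carboxylate (CuTC, 5 mol %), BINOL-derived bis(1-phenylethyl)phosphoramidite (10 mol %), Et2O, −30 °C; then 7 (monomeric, THF), −78 to −40 °C; aq. potassium sodium tartrate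
Reagents that add atoms: none
Why: Copper-catalysed asymmetric conjugate addition of a trialkylaluminium to a 3-substituted cyclopentenone creates quaternary C1 under ligand control. The regiodefined aluminium enolate then undergoes aldol addition to formaldehyde on the face away from the bulkier CH2CO2tBu arm, so C6 ends trans to that arm; C5 stays epimerisable and prefers the same arrangement at equilibrium.

Step 3
Reactants: 9 tert-butyl 2-[(1R,2S)-2-(hydroxymethyl)-1-methyl-3-oxocyclopentyl]acetate
Product: 10 tert-butyl 2-[(1R,2S)-1-methyl-3-oxo-2-{[(triethylsilyl)oxy]methyl}cyclopentyl]acetate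
Conditions: TESCl, imidazole, CH2Cl2, 0 °C
Reagents that add atoms: chlorotriethylsilane CC[Si](Cl)(CC)CC
Why: Silylation of the primary alcohol under near-neutral conditions stops retro-aldol cleavage and dehydration of the aldol. It also installs a primary triethylsilyl ether that can later be oxidised directly; a minor C5 epimer is removed here by chromatography.

Step 4
Reactants: 10 tert-butyl 2-[(1R,2S)-1-methyl-3-oxo-2-{[(triethylsilyl)oxy]methyl}cyclopentyl]acetate; 11 isopropylmagnesium chloride
Product: 12 tert-butyl 2-[(1R,2S,3R)-3-hydroxy-1-methyl-3-(propan-2-yl)-2-{[(triethylsilyl)oxy]methyl}cyclopentyl]acetate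
Conditions: CeCl3 (anhydrous), THF, −78 to 0 °C; aq. NH4Cl
Reagents that add atoms: none
Why: Organocerium addition suppresses enolisation and β-hydride reduction and leaves the tert-butyl ester alone. The isopropyl group attacks the cyclopentanone anti to the adjacent C5 silyloxymethyl group, which puts the new C4 hydroxyl cis to that group and to the C1 methyl (4R).

Step 5
Reactants: 12 tert-butyl 2-[(1R,2S,3R)-3-hydroxy-1-methyl-3-(propan-2-yl)-2-{[(triethylsilyl)oxy]methyl}cyclopentyl]acetate
Product: 13 tert-butyl 2-[(1R,2S,3R)-1-methyl-3-(propan-2-yl)-3-[(triethylsilyl)oxy]-2-{[(triethylsilyl)oxy]methyl}cyclopentyl]acetate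
Conditions: TESOTf, 2,6-lutidine, CH2Cl2, 0 °C to rt
Reagents that add atoms: triethylsilyl trifluoromethanesulfonate CC[Si](CC)(CC)OS(=O)(=O)C(F)(F)F
Why: A silyl triflate with a hindered pyridine base silylates tertiary alcohols. The C4 ether blocks retro-aldol cleavage and elimination once C6 becomes an aldehyde.

Step 6
Reactants: 13 tert-butyl 2-[(1R,2S,3R)-1-methyl-3-(propan-2-yl)-3-[(triethylsilyl)oxy]-2-{[(triethylsilyl)oxy]methyl}cyclopentyl]acetate
Product: 14 2-[(1R,2S,3R)-1-methyl-3-(propan-2-yl)-3-[(triethylsilyl)oxy]-2-{[(triethylsilyl)oxy]methyl}cyclopentyl]acetaldehyde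
Conditions: iBu2AlH, CH2Cl2, −78 °C; aq. potassium sodium tartrate
Reagents that add atoms: none
Why: Partial reduction of an ester by a dialkylaluminium hydride at low temperature stops at the aluminium hemiacetal, which releases the aldehyde on work-up. Silyl ethers are inert.

Step 7
Reactants: 14 2-[(1R,2S,3R)-1-methyl-3-(propan-2-yl)-3-[(triethylsilyl)oxy]-2-{[(triethylsilyl)oxy]methyl}cyclopentyl]acetaldehyde; 15 isopropenylmagnesium bromide
Product: 16 (2RS)-3-methyl-1-[(1R,2S,3R)-1-methyl-3-(propan-2-yl)-3-[(triethylsilyl)oxy]-2-{[(triethylsilyl)oxy]methyl}cyclopentyl]but-3-en-2-ol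
Conditions: THF, −78 to 0 °C; aq. NH4Cl
Reagents that add atoms: none
Why: Grignard 1,2-addition to an unhindered aldehyde. The remote stereocentres give little induction, so both C9 epimers form and both are carried on.

Step 8
Reactants: 16 (2RS)-3-methyl-1-[(1R,2S,3R)-1-methyl-3-(propan-2-yl)-3-[(triethylsilyl)oxy]-2-{[(triethylsilyl)oxy]methyl}cyclopentyl]but-3-en-2-ol
Product: 17 4-methoxybenzyl ether of 16 at the C9 oxygen (1R,4R,5S,9RS in skeleton numbering)
Conditions: NaH, PMBCl, Bu4NI (cat.), THF/DMF, 0 °C to rt
Reagents that add atoms: 4-methoxybenzyl chloride COc1ccc(CCl)cc1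
Why: Williamson etherification of the secondary allylic alkoxide. The 4-methoxybenzyl ether is orthogonal to all silyl groups and is removed oxidatively late in the route.

Step 9
Reactants: 17 4-methoxybenzyl ether of 16
Product: 19 (1R,2R,5R)-2-{(2RS)-2-[(4-methoxyphenyl)methoxy]-3-methylbut-3-en-1-yl}-2-methyl-5-(propan-2-yl)-5-[(triethylsilyl)oxy]cyclopentane-1-carbaldehyde, via alkoxysulfonium chloride 18 (not isolated)
Conditions: (COCl)2, DMSO, CH2Cl2, −78 to −30 °C; then Et3N, −78 to 0 °C
Reagents that add atoms: none
Why: Under Swern conditions a primary triethylsilyl ether is converted directly into the aldehyde through the alkoxysulfonium salt, while tertiary silyl ethers and benzyl-type ethers are untouched. The low temperature and the crowded α-carbon keep C5 from epimerising.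

Step 10
Reactants: 19 (1R,2R,5R)-2-{(2RS)-2-[(4-methoxyphenyl)methoxy]-3-methylbut-3-en-1-yl}-2-methyl-5-(propan-2-yl)-5-[(triethylsilyl)oxy]cyclopentane-1-carbaldehyde
Product: 20 (1R,4R,5S,6S,9RS)-9-[(4-methoxyphenyl)methoxy]-1-methyl-8-methylidene-4-(propan-2-yl)-4-[(triethylsilyl)oxy]-trans-hydroazulen-6-ol (skeleton numbering)
Conditions: Me2AlCl (2.5 equiv), CH2Cl2, −78 to −40 °C; aq. potassium sodium tartrate
Reagents that add atoms: none
Why: Me2AlCl binds the aldehyde oxygen; the terminal isopropenyl carbon C7 attacks C6 while a hydrogen of the allylic methyl passes to oxygen through a six-membered array, and the alcohol–aluminium complex then loses methane to give a chloro(methyl)aluminium alkoxide, which keeps the medium free of protic acid. The closest known reaction type is the Me2AlCl-promoted type 2 intramolecular carbonyl-ene cyclisation of ω-isopropenyl aldehydes to 3-methylenecyclohexanols and 3-methylenecycloheptanols. The seven-membered ring closes by 7-exo-trig attack on the carbonyl carbon with the tether on the central ene carbon C8, so C7 and C8 lie in the ring and the new C8=CH2 bond is exocyclic. The trans ring fusion is not created here but carried over from the trans arrangement of the two arms on C5 and C1 in 19. The new stereocentre C6 is controlled by C5 and its neighbours C1 and C4: the tether holds C7 anti to C4 about the C5–C6 bond, and of the two places left for the aluminium-bound oxygen the one between C4 and C1 (pseudo-axial, leading to the 6α alcohol) clashes 1,3-diaxially with the angular methyl and the C4 silyloxy group. The oxygen should therefore lie next to H-5 and anti to C1, in a twist-boat-like array that a seven-membered ring tolerates, giving the 6β (6S) alcohol. The step needs ene closure to win over Prins-type ionisation with hydride shift from C9 and over loss of the C4 silanol; the mild, proton-scavenging Lewis acid, the non-participating silyl ether on C4 and the low temperature secure this. Both C9 epimers should cyclise because C9 lies outside the ene array.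

Step 11
Reactants: 20 (1R,4R,5S,6S,9RS)-9-[(4-methoxyphenyl)methoxy]-1-methyl-8-methylidene-4-(propan-2-yl)-4-[(triethylsilyl)oxy]-trans-hydroazulen-6-ol
Product: 21 (1R,4R,5S,6S,9RS)-9-[(4-methoxyphenyl)methoxy]-1-methyl-8-methylidene-4-(propan-2-yl)-trans-hydroazulene-4,6-diol
Conditions: Bu4NF, THF, rt to 45 °C; aq. NH4Cl
Reagents that add atoms: none
Why: Fluoride cleaves the tertiary triethylsilyl ether. The resulting 4,6-diol has two hydroxyls that differ sharply in hindrance.

Step 12
Reactants: 21 (1R,4R,5S,6S,9RS)-9-[(4-methoxyphenyl)methoxy]-1-methyl-8-methylidene-4-(propan-2-yl)-trans-hydroazulene-4,6-diol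
Product: 22 (1R,4R,5S,6S,9RS)-6-[(tert-butyldimethylsilyl)oxy]-9-[(4-methoxyphenyl)methoxy]-1-methyl-8-methylidene-4-(propan-2-yl)-trans-hydroazulen-4-ol
Conditions: TBSOTf (1.1 equiv), 2,6-lutidine, CH2Cl2, −78 °C
Reagents that add atoms: tert-butyldimethylsilyl trifluoromethanesulfonate CC(C)(C)[Si](C)(C)OS(=O)(=O)C(F)(F)F
Why: At −78 °C a slight excess of silyl triflate silylates the secondary C6 hydroxyl and leaves the tertiary, isopropyl-flanked C4 hydroxyl free. The bulky silyl group is slow to migrate to the tertiary oxygen.

Step 13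
Reactants: 23 4-hydroxybenzoic acid
Product: 24 tert-butyldimethylsilyl 4-[(tert-butyldimethylsilyl)oxy]benzoate
Conditions: TBSCl (2.2 equiv), imidazole, DMF, rt
Reagents that add atoms: tert-butyldimethylsilyl chloride CC(C)(C)[Si](C)(C)Cl
Why: Exhaustive silylation protects the phenol and turns the acid into a silyl ester, the form needed for neutral conversion to the acid chloride.

Step 14
Reactants: 24 tert-butyldimethylsilyl 4-[(tert-butyldimethylsilyl)oxy]benzoate
Product: 25 4-[(tert-butyldimethylsilyl)oxy]benzoyl chloride
Conditions: (COCl)2, DMF (cat.), CH2Cl2, 0 °C to rt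
Reagents that add atoms: oxalyl chloride ClC(=O)C(Cl)=O
Why: Oxalyl chloride with catalytic DMF converts a silyl ester into the acid chloride without free HCl, with the chlorosilane as by-product, so the phenolic silyl ether is kept.

Step 15
Reactants: 22 (1R,4R,5S,6S,9RS)-6-[(tert-butyldimethylsilyl)oxy]-9-[(4-methoxyphenyl)methoxy]-1-methyl-8-methylidene-4-(propan-2-yl)-trans-hydroazulen-4-ol; 25 4-[(tert-butyldimethylsilyl)oxy]benzoyl chloride
Product: 27 (1R,4R,5S,6S,9RS)-6-[(tert-butyldimethylsilyl)oxy]-9-[(4-methoxyphenyl)methoxy]-1-methyl-8-methylidene-4-(propan-2-yl)-trans-hydroazulen-4-yl 4-[(tert-butyldimethylsilyl)oxy]benzoate, via lithium alkoxide 26 (not isolated)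
Conditions: nBuLi, THF, −78 °C; then 25, −78 to 0 °C
Reagents that add atoms: none
Why: O-Acylation of a lithium tert-alkoxide by an aroyl chloride is the standard way to esterify a hindered tertiary alcohol. It is done at this point because no ketone or enone is yet present that the base could enolise.

Step 16
Reactants: 27 the 4-silyloxybenzoate from step 15
Product: 28 (1R,4R,5S,6S,9RS)-6-[(tert-butyldimethylsilyl)oxy]-9-hydroxy-1-methyl-8-methylidene-4-(propan-2-yl)-trans-hydroazulen-4-yl 4-[(tert-butyldimethylsilyl)oxy]benzoate
Conditions: DDQ, CH2Cl2/pH 7 phosphate buffer, 0 °C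
Reagents that add atoms: none
Why: DDQ cleaves the 4-methoxybenzyl ether oxidatively through the benzylic oxocarbenium ion. Silyl ethers, the aryl ester and the 1,1-disubstituted alkene are inert under buffered conditions.

Step 17
Reactants: 28 the C9 alcohol from step 16
Product: 29 (1R,4R,5S,6S)-6-[(tert-butyldimethylsilyl)oxy]-1-methyl-8-methylidene-9-oxo-4-(propan-2-yl)-trans-hydroazulen-4-yl 4-[(tert-butyldimethylsilyl)oxy]benzoate
Conditions: Dess–Martin periodinane, CH2Cl2, 0 °C to rt
Reagents that add atoms: none
Why: Dess–Martin oxidation of the secondary allylic alcohol. Both C9 epimers converge on a single α-methylene ketone.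

Step 18
Reactants: 29 the α-methylene ketone from step 17
Product: 30 (1R,4R,5S,6S)-6-[(tert-butyldimethylsilyl)oxy]-1,8-dimethyl-9-oxo-4-(propan-2-yl)-trans-hydroazul-7-en-4-yl 4-[(tert-butyldimethylsilyl)oxy]benzoate
Conditions: RhCl3·3H2O (10 mol %), EtOH, 80 °C
Reagents that add atoms: none
Why: Rhodium-hydride addition and elimination moves the exocyclic double bond of an α-methylene ketone into the ring, giving the more substituted conjugated enone as the thermodynamic isomer. Only C7 offers ring hydrogens next to C8, so a single endocyclic enone can form.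

Step 19
Reactants: 30 the bis-silylated enone from step 18
Product: 31 (1R,4R,5S,6S)-6-hydroxy-1,8-dimethyl-9-oxo-4-(propan-2-yl)-trans-hydroazul-7-en-4-yl 4-hydroxybenzoate (the target)
Conditions: HF·pyridine, pyridine, THF, 0 °C to rt
Reagents that add atoms: none
Why: Buffered HF·pyridine removes the aryl and the secondary alkyl silyl ether without forming an alkoxide. The tertiary ester therefore cannot migrate to the freed C6 hydroxyl, and the γ-hydroxy enone never meets base.

## Compound list

1 | 3-ethoxycyclopent-2-en-1-one | CCOC1=CC(=O)CC1 | starting material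
2 | tert-butyl acetate | CC(=O)OC(C)(C)C | starting material
3 | lithium 1-tert-butoxyethen-1-olate (lithium enolate of 2) | [Li]OC(=C)OC(C)(C)C | intermediate
4 | lithium 1-(2-tert-butoxy-2-oxoethyl)-3-ethoxycyclopent-2-en-1-olate (racemic 1,2-adduct) | CCOC1=CC(O[Li])(CC(=O)OC(C)(C)C)CC1 | intermediate
5 | tert-butyl 2-(3-oxocyclopent-1-en-1-yl)acetate | CC(C)(C)OC(=O)CC1=CC(=O)CC1 | intermediate
6 | trimethylaluminium | C[Al](C)C | starting material
7 | formaldehyde (monomeric, from paraformaldehyde) | C=O | starting material
8 | tert-butyl 2-[(1R)-3-[(dimethylalumanyl)oxy]-1-methylcyclopent-2-en-1-yl]acetate | CC(C)(C)OC(=O)C[C@@]1(C)CCC(O[Al](C)C)=C1 | intermediate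
9 | tert-butyl 2-[(1R,2S)-2-(hydroxymethyl)-1-methyl-3-oxocyclopentyl]acetate | OC[C@@H]1[C@@](C)(CC(=O)OC(C)(C)C)CCC1=O | intermediate
10 | tert-butyl 2-[(1R,2S)-1-methyl-3-oxo-2-{[(triethylsilyl)oxy]methyl}cyclopentyl]acetate | CC[Si](CC)(CC)OC[C@@H]1[C@@](C)(CC(=O)OC(C)(C)C)CCC1=O | intermediate
11 | isopropylmagnesium chloride | CC(C)[Mg]Cl | starting material
12 | tert-butyl 2-[(1R,2S,3R)-3-hydroxy-1-methyl-3-(propan-2-yl)-2-{[(triethylsilyl)oxy]methyl}cyclopentyl]acetate | CC[Si](CC)(CC)OC[C@@H]1[C@@](C)(CC(=O)OC(C)(C)C)CC[C@@]1(O)C(C)C | intermediate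
13 | tert-butyl 2-[(1R,2S,3R)-1-methyl-3-(propan-2-yl)-3-[(triethylsilyl)oxy]-2-{[(triethylsilyl)oxy]methyl}cyclopentyl]acetate | CC[Si](CC)(CC)OC[C@@H]1[C@@](C)(CC(=O)OC(C)(C)C)CC[C@@]1(O[Si](CC)(CC)CC)C(C)C | intermediate
14 | 2-[(1R,2S,3R)-1-methyl-3-(propan-2-yl)-3-[(triethylsilyl)oxy]-2-{[(triethylsilyl)oxy]methyl}cyclopentyl]acetaldehyde | CC[Si](CC)(CC)OC[C@@H]1[C@@](C)(CC=O)CC[C@@]1(O[Si](CC)(CC)CC)C(C)C | intermediate
15 | isopropenylmagnesium bromide | CC(=C)[Mg]Br | starting material
16 | (2RS)-3-methyl-1-[(1R,2S,3R)-1-methyl-3-(propan-2-yl)-3-[(triethylsilyl)oxy]-2-{[(triethylsilyl)oxy]methyl}cyclopentyl]but-3-en-2-ol | CC[Si](CC)(CC)OC[C@@H]1[C@@](C)(CC(O)C(C)=C)CC[C@@]1(O[Si](CC)(CC)CC)C(C)C | intermediate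
17 | 4-methoxybenzyl ether of 16 at the C9 oxygen | CC[Si](CC)(CC)OC[C@@H]1[C@@](C)(CC(OCc2ccc(OC)cc2)C(C)=C)CC[C@@]1(O[Si](CC)(CC)CC)C(C)C | intermediate
18 | dimethyl(alkoxy)sulfonium chloride of the C6 oxygen of 17 | C[S+](C)OC[C@@H]1[C@@](C)(CC(OCc2ccc(OC)cc2)C(C)=C)CC[C@@]1(O[Si](CC)(CC)CC)C(C)C.[Cl-] | intermediate
19 | (1R,2R,5R)-2-{(2RS)-2-[(4-methoxyphenyl)methoxy]-3-methylbut-3-en-1-yl}-2-methyl-5-(propan-2-yl)-5-[(triethylsilyl)oxy]cyclopentane-1-carbaldehyde | O=C[C@@H]1[C@@](C)(CC(OCc2ccc(OC)cc2)C(C)=C)CC[C@@]1(O[Si](CC)(CC)CC)C(C)C | intermediate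
20 | (1R,4R,5S,6S,9RS)-9-[(4-methoxyphenyl)methoxy]-1-methyl-8-methylidene-4-(propan-2-yl)-4-[(triethylsilyl)oxy]-trans-hydroazulen-6-ol | C=C1C[C@H](O)[C@@H]2[C@](C)(CC[C@@]2(O[Si](CC)(CC)CC)C(C)C)CC1OCc1ccc(OC)cc1 | intermediate
21 | (1R,4R,5S,6S,9RS)-9-[(4-methoxyphenyl)methoxy]-1-methyl-8-methylidene-4-(propan-2-yl)-trans-hydroazulene-4,6-diol | C=C1C[C@H](O)[C@@H]2[C@](C)(CC[C@@]2(O)C(C)C)CC1OCc1ccc(OC)cc1 | intermediate
22 | (1R,4R,5S,6S,9RS)-6-[(tert-butyldimethylsilyl)oxy]-9-[(4-methoxyphenyl)methoxy]-1-methyl-8-methylidene-4-(propan-2-yl)-trans-hydroazulen-4-ol | C=C1C[C@H](O[Si](C)(C)C(C)(C)C)[C@@H]2[C@](C)(CC[C@@]2(O)C(C)C)CC1OCc1ccc(OC)cc1 | intermediate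
23 | 4-hydroxybenzoic acid | OC(=O)c1ccc(O)cc1 | starting material
24 | tert-butyldimethylsilyl 4-[(tert-butyldimethylsilyl)oxy]benzoate | CC(C)(C)[Si](C)(C)OC(=O)c1ccc(O[Si](C)(C)C(C)(C)C)cc1 | intermediate
25 | 4-[(tert-butyldimethylsilyl)oxy]benzoyl chloride | ClC(=O)c1ccc(O[Si](C)(C)C(C)(C)C)cc1 | intermediate
26 | lithium C4-alkoxide of 22 | C=C1C[C@H](O[Si](C)(C)C(C)(C)C)[C@@H]2[C@](C)(CC[C@@]2(O[Li])C(C)C)CC1OCc1ccc(OC)cc1 | intermediate
27 | (1R,4R,5S,6S,9RS)-6-[(tert-butyldimethylsilyl)oxy]-9-[(4-methoxyphenyl)methoxy]-1-methyl-8-methylidene-4-(propan-2-yl)-trans-hydroazulen-4-yl 4-[(tert-butyldimethylsilyl)oxy]benzoate | C=C1C[C@H](O[Si](C)(C)C(C)(C)C)[C@@H]2[C@](C)(CC[C@@]2(OC(=O)c2ccc(O[Si](C)(C)C(C)(C)C)cc2)C(C)C)CC1OCc1ccc(OC)cc1 | intermediate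
28 | (1R,4R,5S,6S,9RS)-6-[(tert-butyldimethylsilyl)oxy]-9-hydroxy-1-methyl-8-methylidene-4-(propan-2-yl)-trans-hydroazulen-4-yl 4-[(tert-butyldimethylsilyl)oxy]benzoate | C=C1C[C@H](O[Si](C)(C)C(C)(C)C)[C@@H]2[C@](C)(CC[C@@]2(OC(=O)c2ccc(O[Si](C)(C)C(C)(C)C)cc2)C(C)C)CC1O | intermediate
29 | (1R,4R,5S,6S)-6-[(tert-butyldimethylsilyl)oxy]-1-methyl-8-methylidene-9-oxo-4-(propan-2-yl)-trans-hydroazulen-4-yl 4-[(tert-butyldimethylsilyl)oxy]benzoate | C=C1C[C@H](O[Si](C)(C)C(C)(C)C)[C@@H]2[C@](C)(CC[C@@]2(OC(=O)c2ccc(O[Si](C)(C)C(C)(C)C)cc2)C(C)C)CC1=O | intermediate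
30 | (1R,4R,5S,6S)-6-[(tert-butyldimethylsilyl)oxy]-1,8-dimethyl-9-oxo-4-(propan-2-yl)-trans-hydroazul-7-en-4-yl 4-[(tert-butyldimethylsilyl)oxy]benzoate | CC1=C[C@H](O[Si](C)(C)C(C)(C)C)[C@@H]2[C@](C)(CC[C@@]2(OC(=O)c2ccc(O[Si](C)(C)C(C)(C)C)cc2)C(C)C)CC1=O | intermediate
31 | (1R,4R,5S,6S)-6-hydroxy-1,8-dimethyl-9-oxo-4-(propan-2-yl)-trans-hydroazul-7-en-4-yl 4-hydroxybenzoate | CC1=C[C@H](O)[C@@H]2[C@](C)(CC[C@@]2(OC(=O)c2ccc(O)cc2)C(C)C)CC1=O | target

## Step count and least certain steps

Total steps: 19. Longest linear sequence: 17 (steps 1–12 and 15–19); steps 13 and 14 form a two-step side branch.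

**Step 10 (key step).** The most likely failure is poor facial selectivity at C6. Type 2 ene closures normally prefer a chair-like transition state with a pseudo-axial oxygen, which here leads to the 6α alcohol, and this competes with the less congested twist arrangement argued for above. A lesser hazard is ionisation at C8 followed by hydride shift from C9. The fallback sets out from 19 and returns at 21. The cyclisation is run as described and the product is taken on as (6R)-9-[(4-methoxyphenyl)methoxy]-1-methyl-8-methylidene-4-(propan-2-yl)-4-[(triethylsilyl)oxy]-trans-hydroazulen-6-ol F1. Bu4NF gives the 6-epimeric 4,6-diol F2. Dess–Martin oxidation of its only secondary alcohol gives the 4-hydroxy-6-ketone F3. Me4NBH(OAc)3 in MeCN/AcOH at −20 °C (Evans–Saksena reduction) then binds the C4 hydroxyl on the α-face and delivers hydride to the α-face of C6, giving the 4,6-anti diol 21.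

**Step 2.** The hindered aluminium enolate may be captured slowly by formaldehyde, with proton quench and formaldehyde oligomerisation, and the methyl and CH2CO2tBu faces at C5 may not be discriminated well. The fallback sets out from 5 and returns at 9. The same conjugate addition is run, but enolate 8 is silylated with TMSOTf to the isolable tert-butyl 2-[(1R)-1-methyl-3-[(trimethylsilyl)oxy]cyclopent-2-en-1-yl]acetate F4. This is hydroxymethylated in a separate Mukaiyama aldol with aqueous formaldehyde and Sc(OTf)3 in THF. The open transition state and the equilibrating medium favour C6 trans to the larger arm.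

**Step 15.** Acylation of the crowded tertiary alkoxide may be slow, giving time for the C6 silyl group to shift to O4 or for the alkoxide to attack the phenolic silyl ether. The fallback sets out from 22 and returns at 27, and it changes the bond that is made from O–acyl to acyl–aryl. Alkoxide 26 is treated with the small electrophile 1,1′-carbonyldiimidazole to give the C4 imidazole-1-carboxylate F5. The aryl Grignard reagent 4-[(tert-butyldimethylsilyl)oxy]phenylmagnesium bromide F6, made from the commercial aryl bromide and magnesium, then displaces imidazole to give 27. This is the reaction type by which aryl Grignard reagents give tert-butyl esters with di-tert-butyl dicarbonate.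

**Step 18.** Silyl groups may be lost in hot, slightly acidic ethanol before double-bond migration is complete, or the reaction may stall at an exo/endo mixture. The fallback sets out from 29 and returns at 30. Conjugate reduction of the α-methylene ketone with LiBH(sBu)3 at −78 °C and capture of the regiodefined enolate with TMSCl gives the C8=C9 trimethylsilyl enol ether F7. Saegusa–Ito oxidation with Pd(OAc)2 (divalent palladium) in MeCN then gives 30. β-Hydrogen loss from C7 leads to the conjugated endocyclic enone, and loss from the methyl group only returns 29.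

**Step 4.** The branched reagent may enolise or reduce the ketone instead of adding. The fallback sets out from 10 and returns at 12. The hydride-free sp2 reagent 15 is added with CeCl3 to give the isopropenyl carbinol tert-butyl 2-[(1R,2S,3S)-3-hydroxy-1-methyl-3-(prop-1-en-2-yl)-2-{[(triethylsilyl)oxy]methyl}cyclopentyl]acetate F8. Hydrogenation of its only alkene (H2, Pd/C, EtOAc) gives 12.

**Step 6.** The neopentyl-type tert-butyl ester may react sluggishly at −78 °C, and over-reduction sets in on warming. The fallback sets out from 13 and returns at 14. Full reduction with LiAlH4 gives the primary alcohol 2-[(1R,2S,3R)-1-methyl-3-(propan-2-yl)-3-[(triethylsilyl)oxy]-2-{[(triethylsilyl)oxy]methyl}cyclopentyl]ethan-1-ol F9, and Dess–Martin oxidation gives 14.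

## Further compounds

F1 | step 10 | (1R,4R,5S,6R,9RS)-9-[(4-methoxyphenyl)methoxy]-1-methyl-8-methylidene-4-(propan-2-yl)-4-[(triethylsilyl)oxy]-trans-hydroazulen-6-ol | C=C1C[C@@H](O)[C@@H]2[C@](C)(CC[C@@]2(O[Si](CC)(CC)CC)C(C)C)CC1OCc1ccc(OC)cc1
F2 | step 10 | (1R,4R,5S,6R,9RS)-9-[(4-methoxyphenyl)methoxy]-1-methyl-8-methylidene-4-(propan-2-yl)-trans-hydroazulene-4,6-diol | C=C1C[C@@H](O)[C@@H]2[C@](C)(CC[C@@]2(O)C(C)C)CC1OCc1ccc(OC)cc1
F3 | step 10 | (1R,4R,5R,9RS)-4-hydroxy-9-[(4-methoxyphenyl)methoxy]-1-methyl-8-methylidene-4-(propan-2-yl)-trans-hydroazulen-6-one | C=C1CC(=O)[C@@H]2[C@](C)(CC[C@@]2(O)C(C)C)CC1OCc1ccc(OC)cc1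
F4 | step 2 | tert-butyl 2-[(1R)-1-methyl-3-[(trimethylsilyl)oxy]cyclopent-2-en-1-yl]acetate | CC(C)(C)OC(=O)C[C@@]1(C)CCC(O[Si](C)(C)C)=C1
F5 | step 15 | (1R,4R,5S,6S,9RS)-6-[(tert-butyldimethylsilyl)oxy]-9-[(4-methoxyphenyl)methoxy]-1-methyl-8-methylidene-4-(propan-2-yl)-trans-hydroazulen-4-yl 1H-imidazole-1-carboxylate | C=C1C[C@H](O[Si](C)(C)C(C)(C)C)[C@@H]2[C@](C)(CC[C@@]2(OC(=O)n2ccnc2)C(C)C)CC1OCc1ccc(OC)cc1
F6 | step 15 | 4-[(tert-butyldimethylsilyl)oxy]phenylmagnesium bromide | CC(C)(C)[Si](C)(C)Oc1ccc([Mg]Br)cc1
F7 | step 18 | (1R,4R,5S,6S)-6-[(tert-butyldimethylsilyl)oxy]-1,8-dimethyl-4-(propan-2-yl)-9-[(trimethylsilyl)oxy]-trans-hydroazul-8-en-4-yl 4-[(tert-butyldimethylsilyl)oxy]benzoate | CC=1C[C@H](O[Si](C)(C)C(C)(C)C)[C@@H]2[C@](C)(CC[C@@]2(OC(=O)c2ccc(O[Si](C)(C)C(C)(C)C)cc2)C(C)C)CC=1O[Si](C)(C)C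
F8 | step 4 | tert-butyl 2-[(1R,2S,3S)-3-hydroxy-1-methyl-3-(prop-1-en-2-yl)-2-{[(triethylsilyl)oxy]methyl}cyclopentyl]acetate | CC[Si](CC)(CC)OC[C@@H]1[C@@](C)(CC(=O)OC(C)(C)C)CC[C@@]1(O)C(C)=C
F9 | step 6 | 2-[(1R,2S,3R)-1-methyl-3-(propan-2-yl)-3-[(triethylsilyl)oxy]-2-{[(triethylsilyl)oxy]methyl}cyclopentyl]ethan-1-ol | CC[Si](CC)(CC)OC[C@@H]1[C@@](C)(CCO)CC[C@@]1(O[Si](CC)(CC)CC)C(C)C
A1 | alternative 1 | trans-fused 4-hydroxy-hydroazulen-6-one with C9 dioxolane | CC1CC(=O)[C@@H]2[C@](C)(CC[C@@]2(O)C(C)C)CC13OCCO3
A2 | alternative 1 | all-cis decalin 4,6-diol 5-methanesulfonate with C9 dioxolane (C1 bonded to C6) | CC1C[C@]2(O)[C@@H](OS(C)(=O)=O)[C@](O)(C(C)C)CC[C@]2(C)CC13OCCO3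
A3 | alternative 2 | 2-(1-hydroxy-2,2-dimethoxyethyl)-3-methyl-3-(2-methylidenebutyl)cyclopentan-1-one | O=C1CC[C@](C)(CC(=C)CC)[C@H]1[C@@H](O)C(OC)OC
A4 | alternative 2 | 3-(2-methylidenebutyl)cyclopent-2-en-1-one | O=C1CCC(CC(=C)CC)=C1
A5 | alternative 2 | 2,2-dimethoxyacetaldehyde | COC(OC)C=O
A6 | alternative 3 | bicyclic cyclohepta-1,4-diene with C8 methyl ester, C9 silyl enol ether, C4 dioxolane and quaternary C1 | COC(=O)C1=C(O[Si](C)(C)C(C)(C)C)C[C@@]2(C)CCC3(OCCO3)C2=CC1
A7 | alternative 3 | 7-ethenyl-6-methyl-1,4-dioxaspiro[4.4]non-6-ene | C=CC1=C(C)CCC12OCCO2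
A8 | alternative 3 | methyl 3-[(tert-butyldimethylsilyl)oxy]-2-diazobut-3-enoate | COC(=O)C(=[N+]=[N-])C(=C)O[Si](C)(C)C(C)(C)C
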